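All constants were set for the occasion; the result is computed.

I want to know how much target, crystals included, stands at the end of this flask, and which doubling adds most to it.

    gas phase ⇌ dissolved gas, rate k1*(csat - [dissolved gas]) (k1 = 9.8 s⁻¹, csat = 36 mM)
    substrate + dissolved gas → target (k2 = 1.5 L mol⁻¹ s⁻¹)
    substrate → side product A (k3 = 0.022 s⁻¹)
    dissolved gas + target → over-reaction product (k4 = 2.3 L mol⁻¹ s⁻¹)
    crystals ⇌ target, rate k5*(cs5 - [target]) while solid is left; crystals form when [target] > cs5 (cs5 = 6.3 mM, k5 = 2.1 s⁻¹)
    substrate + target → side product B (k6 = 1.1 L mol⁻¹ s⁻¹)

substrate 0.10 M; gas phase 36 mM (held); time 3.0 s

- a species is counted by the substrate in it: one side product B counts as two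
- amounts and yields of target count crystals too
- given per volume of solution although it is solid: crystals
- at the start none of the gas is dissolved
- run time (flask): 3.0 s

- epsilon: doubling the dissolution coefficient of step 5, all else as stated
- eta: doubling the transfer coefficient of step 1, all else as stated
- beta: doubling the solubility in step 5, all else as stated
- gamma: doubling the saturation concentration of gas phase, all else as stated

- the target and crystals together standing at 3.0 s, as a percentage of the substrate charged
- the change that raises the amount of target and crystals together at 3.0 s, in percent of the substrate charged most ("none" if none brings more than 2 percentage points) (epsilon / eta / beta / gamma / none)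
- amount of target and crystals together at 3.0 s, in percent of the substrate charged, after gamma

First the gas. [dissolved gas] climbs towards 36 mM with a time of 0.102 s, and substrate drains it at a constant of 0.150 s⁻¹, far below the transfer coefficient 9.8 s⁻¹. So I put the gas at saturation from the start. Substrate then turns into target by a pseudo-first-order law, with m = 0.0540 s⁻¹, the making constant: the target step's constant times the saturation concentration.

With the path to side product A, substrate falls at d = 0.0760 s⁻¹. Dissolved target is lost to over-reaction and side product B at L = 0.193 s⁻¹, reckoned at the charge. For two steps in series:

Y = m/(L − d) · (exp(−d t) − exp(−L t)) = 10.9%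

Objection: the gas arrives late. The delay is 0.102 s of 3.0 s, so it costs little:

lag = Y/(k t) = 0.37 percentage points, where k is the transfer coefficient

Second objection: Y passes the solubility, 6.30% of the charge, and what lies as crystals escapes L. At the charged rate and with no losses, target reaches that level at tc = 1.17 s, an early estimate. If all the excess lies as crystals and grows evenly:

shelter = L · (Y − s) · (t − tc)/2 = 0.81 points

So I commit to 11.3%.

Doubling the saturation concentration doubles m and the over-reaction part of L. The same three lines then give 17.8%, minus 0.6 points, plus 3.8 points, or 21.0%. The other doublings leave m alone. Doubling the transfer coefficient recovers about 0.18 points, and doubling the solubility lifts it to 12.6%, above Y, which forfeits the shelter. I choose gamma.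

The forecast says 11%, gamma and 19.4%, because “Only doubling the saturation concentration directly doubles the formation rate”.

The simulation gives 11.0%, gamma with a gain of 9.1 points, and 20.1%. Epsilon brings 0.11 points, eta 0.23 points and beta −0.32 points.

In this flask at 3.00 s, the half-life of substrate along the path to target reads 13 s, and ln(2)/m is 12.8 s. The neighbouring flask is this one left until 5.0 s. The same m, d and L give Y = 14.0%, a lag of 0.29 points and a shelter of 2.8 points, so I reckon 16.5%. That neighbouring flask holds 16.3% of target and crystals together, 8.77% of the charge as crystals.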